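## Retrosynthetic overview

1. Pinophilin G ⇒ fluoride deprotection ⇐ acylation of the C8 alcohol of the bicyclic core with silyl-protected orsellinic acid (last bond made).
2. Core ⇒ one [3+3] annulation that makes C3–C4 and C1–C8a: ring B enone acetal 12 (C4 electrophile, C8a nucleophile) plus silyl dienolate 17 (C3 nucleophile, O2–CH2 latent cation at C1).
3. Enabling feature: C4a is the β-carbon of the ring B enone (C6=O, C5=C4a), and both atoms through which ring A (O2, C1, C8a, C4a, C4, C3) joins it are activated by it: exocyclic C4 at the aldehyde level and ring C8a as γ-carbon. O2–C3=C4–C4a=C5–C6=O is a doubly vinylogous ester, so C3=C4 is an aldol condensation and C1 a formaldehyde-level carbon.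
4. Ring B ⇒ Saegusa enone ⇐ CBS desymmetrization of a 2-silyloxy-2-methyl-1,3-dione (sets C8 and, with it, C7) ⇐ Michael–Dieckmann dione; C8a is relayed from C8 in the key step.
5. Order of ring formation: ring B (step 2), then ring A (step 12); the orsellinate ring is bought.

Key step: step 12

Remark: isochromene numbering is used for the core (C1 = OCH2, O2, C3 carries the acrylate, C4a/C8a ring fusion, C6 ketone, C7 carbinol with methyl, C8 ester carbon); ring A is the pyran, ring B the carbocycle.

## Route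

Step 1
Reactants: 1 2,2-dimethoxyacetaldehyde; 2 methyl (triphenylphosphoranylidene)acetate
Product: 3 methyl (E)-4,4-dimethoxybut-2-enoate
Conditions: CH2Cl2, rt
Reagents that add atoms: none
Why: Wittig olefination with a stabilized ylide should give the E-enoate; no stereocenter is formed.

Step 2
Reactants: 3 methyl (E)-4,4-dimethoxybut-2-enoate; 4 methyl 3-oxopentanoate
Product: 6 5-(dimethoxymethyl)-2-methylcyclohexane-1,3-dione, via keto ester 5 (not isolated)
Conditions: NaOMe, MeOH, reflux; then aq. NaOH, 60 °C; then AcOH to pH 5, 60 °C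
Reagents that add atoms: none
Why: Michael addition of the β-keto ester, Dieckmann-type Claisen closure through the ethyl-ketone carbon and hydrolytic decarboxylation form the classical entry to 2-alkyl-5-substituted cyclohexane-1,3-diones; the one stereocenter (acetal-bearing carbon) becomes sp2 in step 7.

Step 3
Reactants: 6 5-(dimethoxymethyl)-2-methylcyclohexane-1,3-dione
Product: 7 5-(dimethoxymethyl)-2-hydroxy-2-methylcyclohexane-1,3-dione
Conditions: dimethyldioxirane, acetone, 0 °C
Reagents that add atoms: dimethyldioxirane CC1(C)OO1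
Why: Epoxidation of the enol of the 2-alkyl-1,3-dione and opening of the epoxide (enol oxidation) should give the 2-hydroxy dione; both diastereomers are achiral and converge in step 7.

Step 4
Reactants: 7 5-(dimethoxymethyl)-2-hydroxy-2-methylcyclohexane-1,3-dione
Product: 8 5-(dimethoxymethyl)-2-methyl-2-(triethylsilyloxy)cyclohexane-1,3-dione
Conditions: Et3SiCl, imidazole, DMAP (cat.), DMF, 40 °C
Reagents that add atoms: chlorotriethylsilane CC[Si](Cl)(CC)CC
Why: Silylation of the tertiary alcohol blocks α-ketol rearrangement and places a bulky group on one face of both carbonyl groups for step 5.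

Step 5
Reactants: 8 5-(dimethoxymethyl)-2-methyl-2-(triethylsilyloxy)cyclohexane-1,3-dione
Product: 9 (2S,3S)-5-(dimethoxymethyl)-3-hydroxy-2-methyl-2-(triethylsilyloxy)cyclohexan-1-one
Conditions: (R)-2-methyl-CBS-oxazaborolidine (0.2 equiv), catecholborane (1.0 equiv), toluene, −78 to −40 °C
Reagents that add atoms: none
Why: Corey–Bakshi–Shibata reduction used as desymmetrization of a 2,2-disubstituted 1,3-dione: the catalyst tells the quaternary flank from the CH2 flank and should fix the carbinol as S, and because hydride enters anti to the silyloxy group it must take the carbonyl that makes the quaternary carbon S, so both centers (the later C8 and C7, oxygens cis) arise in one event.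

Step 6
Reactants: 9 (2S,3S)-5-(dimethoxymethyl)-3-hydroxy-2-methyl-2-(triethylsilyloxy)cyclohexan-1-one
Product: 10 (2S,3S)-5-(dimethoxymethyl)-2-methyl-2,3-bis(triethylsilyloxy)cyclohexan-1-one
Conditions: Et3SiCl, imidazole, DMF, rt
Reagents that add atoms: chlorotriethylsilane CC[Si](Cl)(CC)CC
Why: Silylation of the secondary alcohol gives a poor leaving group at the position that becomes δ to the enone carbonyl; no stereocenter is touched.

Step 7
Reactants: 10 (2S,3S)-5-(dimethoxymethyl)-2-methyl-2,3-bis(triethylsilyloxy)cyclohexan-1-one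
Product: 12 (5S,6S)-3-(dimethoxymethyl)-6-methyl-5,6-bis(triethylsilyloxy)cyclohex-2-en-1-one, via silyl enol ether 11 (not isolated)
Conditions: LiN(iPr)2, Me3SiCl, THF, −78 °C; then Pd(OAc)2 (1.05 equiv), MeCN, rt
Reagents that add atoms: chlorotrimethylsilane C[Si](C)(C)Cl (silicon present only in intermediate 11)
Why: Saegusa–Ito dehydrogenation: the ketone can enolize only toward its CH2 side (the other α-carbon is quaternary) and β-hydride elimination gives the enone, which removes the unassigned stereocenter and leaves the two set ones untouched.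

Step 8
Reactants: 13 glycolaldehyde dimer; 2 methyl (triphenylphosphoranylidene)acetate
Product: 14 methyl (E)-4-hydroxybut-2-enoate
Conditions: THF, reflux
Reagents that add atoms: none
Why: The dimer releases the hydroxy aldehyde, which undergoes Wittig olefination with the stabilized ylide to the E-enoate.

Step 9
Reactants: 14 methyl (E)-4-hydroxybut-2-enoate
Product: 15 methyl (E)-4-(methoxymethoxy)but-2-enoate
Conditions: MeOCH2Cl, iPr2NEt, CH2Cl2, 0 °C to rt
Reagents that add atoms: chloromethyl methyl ether COCCl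
Why: O-Alkylation of the primary alcohol installs the formaldehyde acetal whose CH2 becomes C1 of the target.

Step 10
Reactants: 15 methyl (E)-4-(methoxymethoxy)but-2-enoate
Product: 16 2-(trimethylsilyl)ethyl (E)-4-(methoxymethoxy)but-2-enoate
Conditions: Me3SiCH2CH2OH (3 equiv), Ti(OiPr)4 (0.1 equiv), toluene, 100 °C, methanol distilled off
Reagents that add atoms: 2-(trimethylsilyl)ethanol C[Si](C)(C)CCO
Why: Titanate-catalysed transesterification is neutral, so no alkoxide adds to the enoate, and it gives an ester that fluoride can cleave at the end.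

Step 11
Reactants: 16 2-(trimethylsilyl)ethyl (E)-4-(methoxymethoxy)but-2-enoate
Product: 17 trimethyl{[4-(methoxymethoxy)-1-[2-(trimethylsilyl)ethoxy]buta-1,3-dien-1-yl]oxy}silane
Conditions: LiN(iPr)2, DMPU, THF, −78 °C; then Me3SiCl; used crude
Reagents that add atoms: chlorotrimethylsilane C[Si](C)(C)Cl
Why: γ-Deprotonation of the crotonate and O-silylation give the vinylogous silyl ketene acetal; its double-bond geometry is of no consequence.

Step 12
Reactants: 12 (5S,6S)-3-(dimethoxymethyl)-6-methyl-5,6-bis(triethylsilyloxy)cyclohex-2-en-1-one; 17 trimethyl{[4-(methoxymethoxy)-1-[2-(trimethylsilyl)ethoxy]buta-1,3-dien-1-yl]oxy}silane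
Product: 21 2-(trimethylsilyl)ethyl (E)-3-[(7S,8S,8aS)-7-methyl-6-oxo-7,8-bis(triethylsilyloxy)-1,7,8,8a-tetrahydro-6H-isochromen-3-yl]prop-2-enoate, via acyclic adduct 18 (not isolated), via dienol silane 19 (not isolated), via methoxy pyran 20 (not isolated)
Conditions: 17 (1.1 equiv), Me3SiOTf (0.2 equiv), CH2Cl2, −78 °C; then iPr2NEt (2.5 equiv), Me3SiOTf (2.5 equiv), −78 to 0 °C; then DBU (5 equiv), 0 to 40 °C
Reagents that add atoms: trimethylsilyl trifluoromethanesulfonate C[Si](C)(C)OS(=O)(=O)C(F)(F)F (silicon present only in intermediate 19)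
Why: Proposed new method: catalytic Me3SiOTf ionizes the dimethyl acetal of 12 and dienolate 17 adds through its oxygen-bearing γ-carbon (vinylogous Mukaiyama addition, C3–C4 bond, adduct 18), after which Me3SiOTf/iPr2NEt turns the enone into dienol silane 19 and ionizes the formaldehyde acetal to an O2=C1 oxocarbenium ion that the γ-carbon C8a captures (C1–C8a bond, 20). DBU then removes methanol across C3–C4 by vinylogous E1cB elimination through the ester dienolate and leaves the dienol ether 21. The closest known reaction types are the Mukaiyama aldol–Prins cascade, Prins cyclizations started from formaldehyde acetals and Mukaiyama additions with enol silane formation in the flask; new is their union into a [3+3] annulation of two partners that are each both nucleophile and electrophile. Ring A closes in a 6-(enolendo)-endo-trig mode. C8a is the only new stereocenter that survives (those at C3 and C4 are erased): the tethered cation should add to the diene face anti to the neighbouring C8 silyloxy group, and this epimer (H8 and H8a trans-diaxial) is also the thermodynamic one, which dienolization under DBU can reach. The step needs the acetal of 12 to ionize before the formaldehyde acetal (secured by a first stage at −78 °C without amine, where only the more stabilized oxocarbenium ion forms) and γ-attack of both dienolates (secured by silyl dienolates and, for C8a, by the six-membered ring).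

Step 13
Reactants: 21 2-(trimethylsilyl)ethyl (E)-3-[(7S,8S,8aS)-7-methyl-6-oxo-7,8-bis(triethylsilyloxy)-1,7,8,8a-tetrahydro-6H-isochromen-3-yl]prop-2-enoate
Product: 22 2-(trimethylsilyl)ethyl (E)-3-[(7S,8S,8aS)-8-hydroxy-7-methyl-6-oxo-7-(triethylsilyloxy)-1,7,8,8a-tetrahydro-6H-isochromen-3-yl]prop-2-enoate
Conditions: HF·pyridine, pyridine, THF, 0 °C
Reagents that add atoms: none
Why: Selective desilylation: the secondary silyl ether should cleave faster than the tertiary one next to the quaternary center, and the enol ether, being a vinylogous ester, tolerates the buffered acid.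

Step 14
Reactants: 23 orsellinic acid
Product: 25 2,4-bis(tert-butyldimethylsilyloxy)-6-methylbenzoic acid, via silyl ester 24 (not isolated)
Conditions: tBuMe2SiCl (3.3 equiv), imidazole, DMF, rt; then AcOH/THF/H2O, rt
Reagents that add atoms: tert-butyldimethylsilyl chloride CC(C)(C)[Si](C)(C)Cl
Why: Persilylation followed by selective hydrolysis of the labile silyl ester leaves the two aryl silyl ethers (phenol protection).

Step 15
Reactants: 25 2,4-bis(tert-butyldimethylsilyloxy)-6-methylbenzoic acid; 22 2-(trimethylsilyl)ethyl (E)-3-[(7S,8S,8aS)-8-hydroxy-7-methyl-6-oxo-7-(triethylsilyloxy)-1,7,8,8a-tetrahydro-6H-isochromen-3-yl]prop-2-enoate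
Product: 27 2-(trimethylsilyl)ethyl (E)-3-[(7S,8S,8aS)-8-{[2,4-bis(tert-butyldimethylsilyloxy)-6-methylbenzoyl]oxy}-7-methyl-6-oxo-7-(triethylsilyloxy)-1,7,8,8a-tetrahydro-6H-isochromen-3-yl]prop-2-enoate, via acid chloride 26 (not isolated)
Conditions: 25, (COCl)2, DMF (cat.), CH2Cl2, 0 °C to rt, evaporate; then 22, Et3N, DMAP, CH2Cl2, 40 °C
Reagents that add atoms: oxalyl chloride O=C(Cl)C(=O)Cl (chlorine present only in intermediate 26)
Why: Esterification through the acyl chloride with DMAP catalysis is the activation a 2,6-disubstituted benzoic acid needs; the only free hydroxyl is the secondary C8 alcohol and no stereocenter is involved.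

Step 16
Reactants: 27 2-(trimethylsilyl)ethyl (E)-3-[(7S,8S,8aS)-8-{[2,4-bis(tert-butyldimethylsilyloxy)-6-methylbenzoyl]oxy}-7-methyl-6-oxo-7-(triethylsilyloxy)-1,7,8,8a-tetrahydro-6H-isochromen-3-yl]prop-2-enoate
Product: 28 pinophilin G
Conditions: Bu4NF (6 equiv), AcOH (6 equiv), THF, 0 °C to rt
Reagents that add atoms: none
Why: Global desilylation: fluoride cleaves the two aryl silyl ethers and the tertiary silyl ether and fragments the 2-(trimethylsilyl)ethyl ester to ethylene and the acid, while the acetic acid buffer should prevent retro-oxa-Michael opening of ring A and attack on the hindered aryl ester.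

## Compound list

1 | 2,2-dimethoxyacetaldehyde | COC(OC)C=O | starting material
2 | methyl (triphenylphosphoranylidene)acetate | COC(=O)C=P(c1ccccc1)(c1ccccc1)c1ccccc1 | starting material
3 | methyl (E)-4,4-dimethoxybut-2-enoate | COC(OC)/C=C/C(=O)OC | intermediate
4 | methyl 3-oxopentanoate | CCC(=O)CC(=O)OC | starting material
5 | methyl 2-(dimethoxymethyl)-5-methyl-4,6-dioxocyclohexane-1-carboxylate (keto ester, diastereomer mixture, not isolated) | COC(=O)C1C(C(OC)OC)CC(=O)C(C)C1=O | intermediate
6 | 5-(dimethoxymethyl)-2-methylcyclohexane-1,3-dione | COC(OC)C1CC(=O)C(C)C(=O)C1 | intermediate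
7 | 5-(dimethoxymethyl)-2-hydroxy-2-methylcyclohexane-1,3-dione (cis/trans mixture, both achiral) | COC(OC)C1CC(=O)C(C)(O)C(=O)C1 | intermediate
8 | 5-(dimethoxymethyl)-2-methyl-2-(triethylsilyloxy)cyclohexane-1,3-dione (cis/trans mixture, both achiral) | COC(OC)C1CC(=O)C(C)(O[Si](CC)(CC)CC)C(=O)C1 | intermediate
9 | (2S,3S)-5-(dimethoxymethyl)-3-hydroxy-2-methyl-2-(triethylsilyloxy)cyclohexan-1-one (both C5 epimers) | O[C@H]1CC(C(OC)OC)CC(=O)[C@@]1(C)O[Si](CC)(CC)CC | intermediate
10 | (2S,3S)-5-(dimethoxymethyl)-2-methyl-2,3-bis(triethylsilyloxy)cyclohexan-1-one (both C5 epimers) | CC[Si](CC)(CC)O[C@H]1CC(C(OC)OC)CC(=O)[C@@]1(C)O[Si](CC)(CC)CC | intermediate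
11 | {[(5S,6S)-3-(dimethoxymethyl)-6-methyl-5,6-bis(triethylsilyloxy)cyclohex-1-en-1-yl]oxy}trimethylsilane (silyl enol ether, not isolated) | CC[Si](CC)(CC)O[C@H]1CC(C(OC)OC)C=C(O[Si](C)(C)C)[C@@]1(C)O[Si](CC)(CC)CC | intermediate
12 | (5S,6S)-3-(dimethoxymethyl)-6-methyl-5,6-bis(triethylsilyloxy)cyclohex-2-en-1-one | CC[Si](CC)(CC)O[C@H]1CC(C(OC)OC)=CC(=O)[C@@]1(C)O[Si](CC)(CC)CC | intermediate
13 | glycolaldehyde dimer (1,4-dioxane-2,5-diol) | OC1COC(O)CO1 | starting material
14 | methyl (E)-4-hydroxybut-2-enoate | COC(=O)/C=C/CO | intermediate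
15 | methyl (E)-4-(methoxymethoxy)but-2-enoate | COCOC/C=C/C(=O)OC | intermediate
16 | 2-(trimethylsilyl)ethyl (E)-4-(methoxymethoxy)but-2-enoate | COCOC/C=C/C(=O)OCC[Si](C)(C)C | intermediate
17 | trimethyl{[4-(methoxymethoxy)-1-[2-(trimethylsilyl)ethoxy]buta-1,3-dien-1-yl]oxy}silane (double-bond isomer mixture) | COCOC=CC=C(O[Si](C)(C)C)OCC[Si](C)(C)C | intermediate
18 | 2-(trimethylsilyl)ethyl (E)-5-methoxy-4-(methoxymethoxy)-5-[(4S,5S)-4-methyl-3-oxo-4,5-bis(triethylsilyloxy)cyclohex-1-en-1-yl]pent-2-enoate (acyclic adduct, epimers at chain C4 and C5, not isolated) | CC[Si](CC)(CC)O[C@H]1CC(C(OC)C(OCOC)/C=C/C(=O)OCC[Si](C)(C)C)=CC(=O)[C@@]1(C)O[Si](CC)(CC)CC | intermediate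
19 | dienol silane of 18: ring B as 1-(trimethylsilyloxy)cyclohexa-1,3-diene with C6=C5 and C4a=C8a double bonds (core numbering), ring stereocenters unchanged, not isolated | CC[Si](CC)(CC)O[C@H]1C=C(C(OC)C(OCOC)/C=C/C(=O)OCC[Si](C)(C)C)C=C(O[Si](C)(C)C)[C@@]1(C)O[Si](CC)(CC)CC | intermediate
20 | 2-(trimethylsilyl)ethyl (E)-3-[(7S,8S,8aS)-4-methoxy-7-methyl-6-oxo-7,8-bis(triethylsilyloxy)-3,4,6,7,8,8a-hexahydro-1H-isochromen-3-yl]prop-2-enoate (methoxy pyran, epimers at C3 and C4, not isolated) | CC[Si](CC)(CC)O[C@H]1[C@@H]2COC(/C=C/C(=O)OCC[Si](C)(C)C)C(OC)C2=CC(=O)[C@@]1(C)O[Si](CC)(CC)CC | intermediate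
21 | 2-(trimethylsilyl)ethyl (E)-3-[(7S,8S,8aS)-7-methyl-6-oxo-7,8-bis(triethylsilyloxy)-1,7,8,8a-tetrahydro-6H-isochromen-3-yl]prop-2-enoate | CC[Si](CC)(CC)O[C@H]1[C@@H]2COC(/C=C/C(=O)OCC[Si](C)(C)C)=CC2=CC(=O)[C@@]1(C)O[Si](CC)(CC)CC | intermediate
22 | 2-(trimethylsilyl)ethyl (E)-3-[(7S,8S,8aS)-8-hydroxy-7-methyl-6-oxo-7-(triethylsilyloxy)-1,7,8,8a-tetrahydro-6H-isochromen-3-yl]prop-2-enoate | O[C@H]1[C@@H]2COC(/C=C/C(=O)OCC[Si](C)(C)C)=CC2=CC(=O)[C@@]1(C)O[Si](CC)(CC)CC | intermediate
23 | orsellinic acid (2,4-dihydroxy-6-methylbenzoic acid) | Cc1cc(O)cc(O)c1C(=O)O | starting material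
24 | tert-butyldimethylsilyl 2,4-bis(tert-butyldimethylsilyloxy)-6-methylbenzoate (silyl ester, not isolated) | Cc1cc(O[Si](C)(C)C(C)(C)C)cc(O[Si](C)(C)C(C)(C)C)c1C(=O)O[Si](C)(C)C(C)(C)C | intermediate
25 | 2,4-bis(tert-butyldimethylsilyloxy)-6-methylbenzoic acid | Cc1cc(O[Si](C)(C)C(C)(C)C)cc(O[Si](C)(C)C(C)(C)C)c1C(=O)O | intermediate
26 | 2,4-bis(tert-butyldimethylsilyloxy)-6-methylbenzoyl chloride (not isolated) | Cc1cc(O[Si](C)(C)C(C)(C)C)cc(O[Si](C)(C)C(C)(C)C)c1C(=O)Cl | intermediate
27 | 2-(trimethylsilyl)ethyl (E)-3-[(7S,8S,8aS)-8-{[2,4-bis(tert-butyldimethylsilyloxy)-6-methylbenzoyl]oxy}-7-methyl-6-oxo-7-(triethylsilyloxy)-1,7,8,8a-tetrahydro-6H-isochromen-3-yl]prop-2-enoate | Cc1cc(O[Si](C)(C)C(C)(C)C)cc(O[Si](C)(C)C(C)(C)C)c1C(=O)O[C@H]1[C@@H]2COC(/C=C/C(=O)OCC[Si](C)(C)C)=CC2=CC(=O)[C@@]1(C)O[Si](CC)(CC)CC | intermediate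
28 | pinophilin G, (E)-3-[(7S,8S,8aS)-8-(2,4-dihydroxy-6-methylbenzoyl)oxy-7-hydroxy-7-methyl-6-oxo-1,7,8,8a-tetrahydro-6H-isochromen-3-yl]prop-2-enoic acid | Cc1cc(O)cc(O)c1C(=O)O[C@H]1[C@@H]2COC(/C=C/C(=O)O)=CC2=CC(=O)[C@@]1(C)O | target

## Step count and risks

Total step count: 16. Longest linear sequence: 11 steps (steps 1–7, 12, 13, 15, 16).

**Step 12 (proposed new method).**
- What may go wrong: the C8 silyloxy group may ionize from the dienol silane (vinylogous elimination) before ring closure.
- The methoxymethyl cation may be transferred to another nucleophile instead of being captured at C8a.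
- In the base stage, ring A may open at O2–C3, or loss of methanol may stay incomplete.

Fallback with known reactions, setting out from 12 and 14 and coming back at 21. The acetal of 12 is unmasked without aqueous acid (Et3SiOTf, 2,4,6-collidine; then water) to the aldehyde (4S,5S)-4-methyl-3-oxo-4,5-bis(triethylsilyloxy)cyclohex-1-ene-1-carbaldehyde F1. In parallel, 14 is transesterified (Me3SiCH2CH2OH, Ti(OiPr)4) to 2-(trimethylsilyl)ethyl (E)-4-hydroxybut-2-enoate F2 and oxidized with MnO2 to 2-(trimethylsilyl)ethyl (E)-4-oxobut-2-enoate F3. Pudovik addition of diethyl phosphite (Et3N cat.) converts F3 into 2-(trimethylsilyl)ethyl (E)-4-(diethoxyphosphoryl)-4-hydroxybut-2-enoate F4, which is protected (MeOCH2Cl, iPr2NEt) as 2-(trimethylsilyl)ethyl (E)-4-(diethoxyphosphoryl)-4-(methoxymethoxy)but-2-enoate F5. Horner–Wadsworth–Emmons olefination of F1 with the sodium salt of F5 (NaN(SiMe3)2, THF, −78 °C) should place the C3=C4 double bond directly, mainly with O2 cis to ring B, to give the methoxymethyl dienol ether F6. A separate Prins-type closure (Me3SiOTf, Et3N, CH2Cl2, −40 °C: dienol silane formation, ionization of the formaldehyde acetal, capture at C8a) then makes C1–C8a and gives 21 with no elimination step.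

**Step 5.**
- What may go wrong: poor discrimination between the two carbonyl groups or their faces (low enantiomeric or diastereomeric purity), or reduction of both ketones.

Fallback, setting out from 8 and coming back at 9. Substrate-controlled reduction (NaBH4, CeCl3, MeOH, −78 °C; hydride anti to the silyloxy group) gives the racemic cis hydroxy ketone rac-(2S*,3S*)-5-(dimethoxymethyl)-3-hydroxy-2-methyl-2-(triethylsilyloxy)cyclohexan-1-one F7. Kinetic resolution with Candida antarctica lipase B and vinyl acetate in tert-butyl methyl ether should, by the empirical rule for lipases, acetylate the 3R enantiomer to the acetate (1R,2R)-5-(dimethoxymethyl)-2-methyl-3-oxo-2-(triethylsilyloxy)cyclohexyl acetate F8 and leave 9 for separation. At most half of the material is used.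

**Step 15.**
- What may go wrong: slow acylation of the hindered alcohol by the 2,6-disubstituted aroyl chloride, during which amine base may open ring A (retro-oxa-Michael) or epimerize C8a.

Fallback, setting out from 23 and 22 and coming back at 28. Orsellinic acid 23 is condensed with acetone ((CF3CO)2O, CF3CO2H) to 7-hydroxy-2,2,5-trimethyl-4H-1,3-benzodioxin-4-one F9 and silylated (tBuMe2SiCl, imidazole) to 7-(tert-butyldimethylsilyloxy)-2,2,5-trimethyl-4H-1,3-benzodioxin-4-one F10. Irradiation of F10 (300 nm, CH2Cl2) with 22 expels acetone and gives an acyl ketene that the alcohol traps under neutral conditions, forming the salicylate 2-(trimethylsilyl)ethyl (E)-3-[(7S,8S,8aS)-8-{[4-(tert-butyldimethylsilyloxy)-2-hydroxy-6-methylbenzoyl]oxy}-7-methyl-6-oxo-7-(triethylsilyloxy)-1,7,8,8a-tetrahydro-6H-isochromen-3-yl]prop-2-enoate F11. The fluoride treatment of step 16 converts F11 into 28.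

Further compounds
F1 | step 12 | (4S,5S)-4-methyl-3-oxo-4,5-bis(triethylsilyloxy)cyclohex-1-ene-1-carbaldehyde | CC[Si](CC)(CC)O[C@H]1CC(C=O)=CC(=O)[C@@]1(C)O[Si](CC)(CC)CC
F2 | step 12 | 2-(trimethylsilyl)ethyl (E)-4-hydroxybut-2-enoate | OC/C=C/C(=O)OCC[Si](C)(C)C
F3 | step 12 | 2-(trimethylsilyl)ethyl (E)-4-oxobut-2-enoate | O=C/C=C/C(=O)OCC[Si](C)(C)C
F4 | step 12 | 2-(trimethylsilyl)ethyl (E)-4-(diethoxyphosphoryl)-4-hydroxybut-2-enoate | CCOP(=O)(OCC)C(O)/C=C/C(=O)OCC[Si](C)(C)C
F5 | step 12 | 2-(trimethylsilyl)ethyl (E)-4-(diethoxyphosphoryl)-4-(methoxymethoxy)but-2-enoate | CCOP(=O)(OCC)C(OCOC)/C=C/C(=O)OCC[Si](C)(C)C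
F6 | step 12 | 2-(trimethylsilyl)ethyl (2E)-4-(methoxymethoxy)-5-[(4S,5S)-4-methyl-3-oxo-4,5-bis(triethylsilyloxy)cyclohex-1-en-1-yl]penta-2,4-dienoate (O2 cis to ring B) | CC[Si](CC)(CC)O[C@H]1CC(/C=C(OCOC)/C=C/C(=O)OCC[Si](C)(C)C)=CC(=O)[C@@]1(C)O[Si](CC)(CC)CC
F7 | step 5 | rac-(2S*,3S*)-5-(dimethoxymethyl)-3-hydroxy-2-methyl-2-(triethylsilyloxy)cyclohexan-1-one (racemate, oxygens cis) | OC1CC(C(OC)OC)CC(=O)C1(C)O[Si](CC)(CC)CC
F8 | step 5 | (1R,2R)-5-(dimethoxymethyl)-2-methyl-3-oxo-2-(triethylsilyloxy)cyclohexyl acetate | CC(=O)O[C@@H]1CC(C(OC)OC)CC(=O)[C@]1(C)O[Si](CC)(CC)CC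
F9 | step 15 | 7-hydroxy-2,2,5-trimethyl-4H-1,3-benzodioxin-4-one | Cc1cc(O)cc2OC(C)(C)OC(=O)c12
F10 | step 15 | 7-(tert-butyldimethylsilyloxy)-2,2,5-trimethyl-4H-1,3-benzodioxin-4-one | Cc1cc(O[Si](C)(C)C(C)(C)C)cc2OC(C)(C)OC(=O)c12
F11 | step 15 | 2-(trimethylsilyl)ethyl (E)-3-[(7S,8S,8aS)-8-{[4-(tert-butyldimethylsilyloxy)-2-hydroxy-6-methylbenzoyl]oxy}-7-methyl-6-oxo-7-(triethylsilyloxy)-1,7,8,8a-tetrahydro-6H-isochromen-3-yl]prop-2-enoate | Cc1cc(O[Si](C)(C)C(C)(C)C)cc(O)c1C(=O)O[C@H]1[C@@H]2COC(/C=C/C(=O)OCC[Si](C)(C)C)=CC2=CC(=O)[C@@]1(C)O[Si](CC)(CC)CC
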